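A small charge of free catalyst, 27 µM against 10 mM of starting material, has to outrun a reaction that needs no catalyst at all. The one quantity carried here is that leak.

all flasks: starting material 10 mM; free catalyst 27 µM

| flask | second substrate | partner | protic impurity | remark |
|---|---|---|---|---|
| spring | 5 mM | 5 mM | 1 mM | the very flask that is asked about, followed so far |
| dawn | 5 mM | 10 mM | 1 mM | run made earlier |
| flask | 5.00 mM | 5.00 mM | 1.00 mM |  |

| run | time / min | target / % | starting material / % |
|---|---|---|---|
| spring | 2.00 | 6 | 93 |
| spring | 4.00 | 12 | 83 |
| spring | 6.00 | 17 | 80 |
| spring | 8.00 | 21 | 72 |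
| spring | 10.0 | 20 | 72 |
| spring | 12.0 | 26 | 69 |
| dawn | 10.0 | 41 | 53 |
| dawn | 20.0 | 56 | 36 |
| dawn | 30.0 | 68 | 31 |
| dawn | 40.0 | 67 | 27 |
| dawn | 50.0 | 69 | 21 |
| dawn | 60.0 | 67 | 20 |

(scatter of a reading: 2 percentage points)

- factor on the rate of making target when 30 % of the starting material are converted if free catalyst is charged twice over
- factor on the rate when 30 % of the starting material are converted if free catalyst is charged at 2.5 µM instead

- a species is counted by the starting material in it: one homo dimer counts as two
- candidate steps: partner + protic impurity -> quenched reagent; 2 starting material -> homo dimer; second substrate + free catalyst <-> catalyst intermediate B; starting material + free catalyst <-> catalyst intermediate A; partner + catalyst intermediate B -> free catalyst + second product; partner + catalyst intermediate A -> free catalyst + target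
- no earlier run changes the charge of free catalyst; that part of a forecast is a guess

1. In the spring run, target and starting material together fall short of the charge. Over the last three readings the shortfall averages 0.0667 mM min⁻¹. This mean rate of loss of starting material that never reaches target, taken as homo dimer, is the leak; it is a reading and carries the scatter.

2. Spring passes 30 % conversion near 11.0 min. The leak has then taken 0.734 mM, so target holds 2.27 mM, a mean of 0.206 mM min⁻¹.

3. Dawn's target levels off near 6.77 mM. Taking all of dawn's 10 mM of partner as used by then, each target costs 1.48 partner, so spring keeps [partner] = 1.65 mM.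

4. Dawn has about twice spring's target at 10.0 min, so the rate is taken as proportional to [partner]. Proportionality to catalyst is a guess. With double catalyst, 30 % comes at 6.27 min, [partner] is 1.19 mM, and the factor is 1.44.

5. At 2.5 µM, 30 % comes at 35.0 min, with target only 0.668 mM. The weak link is step 3: protic impurity takes partner by the clock, not per target. Reforged, the 1.00 mM of impurity is reckoned as spent evenly over dawn's first 30.0 min, and second product costs 0.328 per target. At 30 %, [partner] is then 1.62 mM in spring, 1.36 mM with double catalyst, and 3.11 mM at 2.5 µM, where the reckoned time runs past that span. The reckoned factors become 1.68 and 0.178.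

The forecast differs, with 1.5 and 0.26, and holds that “Doubling catalyst halves the dimer share”.

The flask gives 1.75 and 0.157.

    partner + protic impurity → quenched reagent (k = 0.110 M⁻¹ s⁻¹)
    2 starting material → homo dimer (k = 0.00720 M⁻¹ s⁻¹)
    second substrate + free catalyst ⇌ catalyst intermediate B (K = 11000 M⁻¹, k = 12.0 M⁻¹ s⁻¹)
    starting material + free catalyst ⇌ catalyst intermediate A (K = 120 M⁻¹, k = 93.0 M⁻¹ s⁻¹)
    partner + catalyst intermediate B → free catalyst + second product (k = 28.0 M⁻¹ s⁻¹)
    partner + catalyst intermediate A → free catalyst + target (k = 150 M⁻¹ s⁻¹)

Doubling lands above the reckoned 1.68, while 2.5 µM lands near 0.178. In this flask homo dimer stands at 4.10 % after 0.100 h, and the leak gives 4.00 % for that time. Up to 10.8 min the leak accounts for 0.720 mM of the 3.00 mM converted. Second substrate lowers the rate at 30 % in this flask, with an apparent order of −0.54, and the turning of partner + catalyst intermediate B into free catalyst + second product is the largest single effect on that order: without that step, the order is −0.92.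

The numbers in the tables come from a simulation from invented constants; the scatter is artificial.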